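**Retrosynthetic overview**
- Feature: C2 is benzylic to ring B and para to its 4'-OH. C3–H lies between C2, the ester and ring A. Ionising C2 gives the ring B para-quinone methide, in which C2 is planar and C3–H is labile, so both stereocentres can be written last from a stereorandom precursor.
- Last disconnection: O1–C2. The dihydrofuran is the only ring formed, and it is formed last. Rings A and B are bought. This leads back to the fully unprotected aldol.
- Before that: the C5–vinyl bond by a Heck reaction with methyl acrylate, and C2–C3 by an unselective lithium aldol between a ring A arylacetate and silylated protocatechualdehyde.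
- The ring A arylacetate comes from 2,3-dihydroxybenzaldehyde by C5 bromination, silylation, Wittig methoxymethylenation and oxidation of the enol ether.

Key step: step 9

Assumption: the sense of induction of the chiral acid cannot be predicted for this new reaction. The catalyst is defined as whichever antipode is shown by screening to lead to the (2R,3R) product.

Step 1
Reactants: 1 2,3-dihydroxybenzaldehyde
Product: 2 5-bromo-2,3-dihydroxybenzaldehyde
Conditions: Br2, NaOAc, AcOH, rt
Reagents that add atoms: bromine, BrBr
Why: Electrophilic aromatic bromination should go to C5, the one position para to the 2-hydroxyl and meta to the formyl group, because the positions activated by the 3-hydroxyl are ortho or para to the deactivating aldehyde.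

Step 2
Reactants: 2 5-bromo-2,3-dihydroxybenzaldehyde
Product: 3 5-bromo-2,3-bis(tert-butyldimethylsilyloxy)benzaldehyde
Conditions: TBSCl, imidazole, DMF, rt
Reagents that add atoms: tert-butyldimethylsilyl chloride, CC(C)(C)[Si](C)(C)Cl
Why: Imidazole-promoted silylation caps both phenols as aryl silyl ethers, which tolerate ylide, amide base and palladium and later leave with fluoride without touching ester, alkene or carbinol.

Step 3
Reactants: 3 5-bromo-2,3-bis(tert-butyldimethylsilyloxy)benzaldehyde
Product: 4 5-bromo-1-(2-methoxyethenyl)-2,3-bis(tert-butyldimethylsilyloxy)benzene (E/Z mixture)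
Conditions: MeOCH2PPh3Cl, KN(SiMe3)2, THF, 0 °C; then 3, −78 °C to rt
Reagents that add atoms: (methoxymethyl)triphenylphosphonium chloride, COC[P+](c1ccccc1)(c1ccccc1)c1ccccc1.[Cl-]
Why: The Wittig methoxymethylenation, run with ylide preformed from a slight deficit of base, adds the missing carbon without attacking the aryl silyl ethers, and the alkene geometry does not matter because both isomers converge in step 4.

Step 4
Reactants: 4 5-bromo-1-(2-methoxyethenyl)-2,3-bis(tert-butyldimethylsilyloxy)benzene
Product: 5 methyl 2-[5-bromo-2,3-bis(tert-butyldimethylsilyloxy)phenyl]acetate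
Conditions: [C5H5NH][CrO3Cl], Celite, CH2Cl2, rt
Reagents that add atoms: pyridinium chlorochromate, [O-][Cr](=O)(=O)Cl.c1cc[nH+]cc1
Why: The known chlorochromate oxidation of enol ethers to esters (oxygen delivered to the methoxy-bearing carbon, then a 1,2-hydride shift) gives the methyl ester directly, and aryl silyl ethers and the aryl bromide are inert to this reagent.

Step 5
Reactants: 6 3,4-dihydroxybenzaldehyde
Product: 7 3,4-bis(tert-butyldimethylsilyloxy)benzaldehyde
Conditions: TBSCl, imidazole, DMF, rt
Reagents that add atoms: tert-butyldimethylsilyl chloride, CC(C)(C)[Si](C)(C)Cl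
Why: The same imidazole-promoted silylation masks the ring B catechol, so that the aldehyde meets the enolate with no acidic proton present.

Step 6
Reactants: 5 methyl 2-[5-bromo-2,3-bis(tert-butyldimethylsilyloxy)phenyl]acetate; 7 3,4-bis(tert-butyldimethylsilyloxy)benzaldehyde
Product: 10 methyl 2-[5-bromo-2,3-bis(tert-butyldimethylsilyloxy)phenyl]-3-[3,4-bis(tert-butyldimethylsilyloxy)phenyl]-3-hydroxypropanoate (all four stereoisomers), via lithium enolate 8 (not isolated), via lithium aldolate 9 (not isolated)
Conditions: LiN(i-Pr)2, THF, −78 °C; then 7, −78 °C; AcOH quench at −78 °C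
Reagents that add atoms: none
Why: The lithium ester-enolate aldol addition forms C2–C3 with no control sought at either new centre, since both are erased in step 9, and the cold acetic acid quench forestalls retro-aldol cleavage and silyl migration.

Step 7
Reactants: 10 the bromo aldol; 11 methyl acrylate
Product: 12 methyl (E)-3-{3,4-bis(tert-butyldimethylsilyloxy)-5-[1-(3,4-bis(tert-butyldimethylsilyloxy)phenyl)-1-hydroxy-3-methoxy-3-oxopropan-2-yl]phenyl}acrylate (four stereoisomers at the sp3 centres)
Conditions: Pd2(dba)3 (cat.), [HP(t-Bu)3]BF4 (cat.), Cy2NMe, dioxane, rt to 40 °C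
Reagents that add atoms: none
Why: The Mizoroki–Heck reaction with zerovalent palladium and bulky, electron-rich P(t-Bu)3 couples electron-rich aryl bromides with free ortho positions near room temperature, the tertiary amine is too weak to cause retro-aldol or dehydration, and syn insertion followed by syn beta-hydride elimination gives the E alkene.

Step 8
Reactants: 12 the tetrasilylated Heck product
Product: 13 methyl (E)-3-{3,4-dihydroxy-5-[1-(3,4-dihydroxyphenyl)-1-hydroxy-3-methoxy-3-oxopropan-2-yl]phenyl}acrylate (all four stereoisomers)
Conditions: Bu4NF/AcOH (1:1, 5 equiv), THF, 0 °C, Ar; pH 5 buffer work-up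
Reagents that add atoms: none
Why: Fluoride cleaves aryl silyl ethers quickly at 0 °C, and the equimolar acetic acid keeps the freed phenols protonated, which should suppress lactonisation of the C7a oxygen onto the ester, retro-aldol cleavage and base-induced quinone methide formation.

Step 9
Reactants: 13 the unprotected aldol (stereoisomer mixture)
Product: 16 methyl (2R,3R)-2-(3,4-dihydroxyphenyl)-7-hydroxy-5-[(E)-3-methoxy-3-oxoprop-1-enyl]-2,3-dihydrobenzofuran-3-carboxylate (target), via ring B para-quinone methide 14 (not isolated), via alpha-aryl-4-hydroxycinnamate tautomer 15 (not isolated)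
Conditions: 3,3'-bis(2,4,6-triisopropylphenyl)-1,1'-binaphthyl-2,2'-diyl N-triflylphosphoramide (10 mol %, enantiomer giving the 2R,3R product), 3 Å MS, CH2Cl2–MeCN 9:1 (5 mM), −20 °C, Ar, dark
Reagents that add atoms: none
Why: Proposed new method: the strong chiral Brønsted acid protonates the C2 carbinol of any stereoisomer of 13 and the 4'-hydroxyl of ring B expels water to give para-quinone methide 14 with a planar C2, whose C3–H (flanked by the ester, ring A and the quinone methide pi system) is taken by the phosphoramidate to give achiral 15 and returned by the acid, so the C3 epimers of 14 interconvert. The closest known reactions are chiral phosphoric acid-catalysed 1,6-additions to para-quinone methides generated in situ from para-hydroxybenzyl alcohols and the trans-selective closure of such aldols by achiral acids, and what is untested is an intramolecular phenol nucleophile on a fully unprotected substrate coupled to a racemising neighbouring centre. The dihydrofuran ring closes 5-exo-trig, the C7a oxygen attacking C2 of the exocyclic C2=C1' bond to form O1–C2 while ring B rearomatises. C2 is set by the catalyst, whose acidic N–H should bind the C4' carbonyl and whose P=O should bind the C7a hydroxyl so that the 3,3'-aryl walls leave one face of C2 open, and C3 is set by Curtin–Hammett selection of the faster-closing C3 epimer of 14 (equivalently by face-selective protonation of 15), reinforced by the substrate's preference for a transition state with ring B anti to the ester, which leads to the trans (2R,3R) isomer. The step needs chemoselectivity for the C7a hydroxyl and kinetic control: the C7 hydroxyl is meta to C3a and cannot bridge to C2, the ring B hydroxyls belong to the electrophile, dilution and sieves suppress intermolecular phenol or water addition, and the low basicity of O1 in 16 (conjugated with ring A and its para acrylate) together with the low temperature should keep the product from re-ionising and the ortho-hydroxyarylacetate from lactonising.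

**Compound list**
1 | 2,3-dihydroxybenzaldehyde | O=Cc1cccc(O)c1O | starting material
2 | 5-bromo-2,3-dihydroxybenzaldehyde | O=Cc1cc(Br)cc(O)c1O | intermediate
3 | 5-bromo-2,3-bis(tert-butyldimethylsilyloxy)benzaldehyde | O=Cc1cc(Br)cc(O[Si](C)(C)C(C)(C)C)c1O[Si](C)(C)C(C)(C)C | intermediate
4 | 5-bromo-1-(2-methoxyethenyl)-2,3-bis(tert-butyldimethylsilyloxy)benzene (E/Z mixture) | COC=Cc1cc(Br)cc(O[Si](C)(C)C(C)(C)C)c1O[Si](C)(C)C(C)(C)C | intermediate
5 | methyl 2-[5-bromo-2,3-bis(tert-butyldimethylsilyloxy)phenyl]acetate | COC(=O)Cc1cc(Br)cc(O[Si](C)(C)C(C)(C)C)c1O[Si](C)(C)C(C)(C)C | intermediate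
6 | 3,4-dihydroxybenzaldehyde | O=Cc1ccc(O)c(O)c1 | starting material
7 | 3,4-bis(tert-butyldimethylsilyloxy)benzaldehyde | O=Cc1ccc(O[Si](C)(C)C(C)(C)C)c(O[Si](C)(C)C(C)(C)C)c1 | intermediate
8 | lithium enolate of 5 (not isolated) | [Li+].COC([O-])=Cc1cc(Br)cc(O[Si](C)(C)C(C)(C)C)c1O[Si](C)(C)C(C)(C)C | intermediate
9 | lithium aldolate of 10 (not isolated, stereoisomer mixture) | [Li+].COC(=O)C(C([O-])c1ccc(O[Si](C)(C)C(C)(C)C)c(O[Si](C)(C)C(C)(C)C)c1)c1cc(Br)cc(O[Si](C)(C)C(C)(C)C)c1O[Si](C)(C)C(C)(C)C | intermediate
10 | methyl 2-[5-bromo-2,3-bis(tert-butyldimethylsilyloxy)phenyl]-3-[3,4-bis(tert-butyldimethylsilyloxy)phenyl]-3-hydroxypropanoate (four stereoisomers) | COC(=O)C(C(O)c1ccc(O[Si](C)(C)C(C)(C)C)c(O[Si](C)(C)C(C)(C)C)c1)c1cc(Br)cc(O[Si](C)(C)C(C)(C)C)c1O[Si](C)(C)C(C)(C)C | intermediate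
11 | methyl acrylate | C=CC(=O)OC | starting material
12 | methyl (E)-3-{3,4-bis(tert-butyldimethylsilyloxy)-5-[1-(3,4-bis(tert-butyldimethylsilyloxy)phenyl)-1-hydroxy-3-methoxy-3-oxopropan-2-yl]phenyl}acrylate (four stereoisomers) | COC(=O)/C=C/c1cc(O[Si](C)(C)C(C)(C)C)c(O[Si](C)(C)C(C)(C)C)c(c1)C(C(=O)OC)C(O)c1ccc(O[Si](C)(C)C(C)(C)C)c(O[Si](C)(C)C(C)(C)C)c1 | intermediate
13 | methyl (E)-3-{3,4-dihydroxy-5-[1-(3,4-dihydroxyphenyl)-1-hydroxy-3-methoxy-3-oxopropan-2-yl]phenyl}acrylate (four stereoisomers, key-step precursor) | COC(=O)/C=C/c1cc(O)c(O)c(c1)C(C(=O)OC)C(O)c1ccc(O)c(O)c1 | intermediate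
14 | ring B para-quinone methide (not isolated; C3 and exocyclic alkene geometry undefined) | COC(=O)/C=C/c1cc(O)c(O)c(c1)C(C(=O)OC)C=C1C=CC(=O)C(O)=C1 | intermediate
15 | methyl 2-{2,3-dihydroxy-5-[(E)-3-methoxy-3-oxoprop-1-enyl]phenyl}-3-(3,4-dihydroxyphenyl)acrylate (not isolated; C2=C3 geometry undefined) | COC(=O)/C=C/c1cc(O)c(O)c(c1)C(C(=O)OC)=Cc1ccc(O)c(O)c1 | intermediate
16 | methyl (2R,3R)-2-(3,4-dihydroxyphenyl)-7-hydroxy-5-[(E)-3-methoxy-3-oxoprop-1-enyl]-2,3-dihydrobenzofuran-3-carboxylate | COC(=O)/C=C/c1cc(O)c2c(c1)[C@@H](C(=O)OC)[C@H](c1ccc(O)c(O)c1)O2 | target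

**Totals**
Total step count: 9.
Longest linear sequence: 8 (steps 1 to 4 and 6 to 9). Step 5 is a one-step side branch.

**Steps most likely to fail**

1. Step 9.
   - What may go wrong:
     - Ring closure may outrun the scrambling of C3, so the two C3 series close separately.
     - The four phenols may offer competing hydrogen-bond sites and lower the facial selectivity at C2.
     - The material may rest at the aromatic tautomer 15.
     - Slow re-ionisation of the O1–C2 bond may erode the enantiopurity.
     - The C7a hydroxyl may lactonise onto the C3 ester.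
   - Fallback, from 13 back to 16, by known chemistry only: 13 is stirred with a catalytic achiral sulfonic acid (p-TsOH·H2O) in CH2Cl2–MeCN at room temperature. This is the established trans-selective acid closure of such aldols through the same quinone methide. It should give the racemic trans-dihydrobenzofuran, that is 16 together with its (2S,3S) enantiomer F1. The two are then separated by preparative HPLC on a polysaccharide carbamate chiral stationary phase, and the (2R,3R) fraction is 16. Catalyst control is given up in favour of racemic synthesis plus resolution.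

2. Step 8.
   - What may go wrong:
     - The transient C7a phenoxide may lactonise onto the neighbouring methyl ester.
     - The free beta-hydroxy ester may cleave by retro-aldol.
     - The ring may close early without stereocontrol on contact with fluoride or silica.
     - Air may oxidise the two catechols.
   - Fallback, from 12 back into the key step at 14: the carbinol of 12 is methylated with Me3OBF4 and 1,8-bis(dimethylamino)naphthalene in CH2Cl2 to give the C2 methyl ether F2, which cannot undergo retro-aldol cleavage. Buffered fluoride then frees the tetraphenol methyl ether F3. Under the conditions of step 9, F3 should ionise like any para-hydroxybenzyl ether, losing methanol in place of water to give 14 and then 16. The released methanol also works against lactone formation. The leaving group of the precursor is changed, not only the deprotection recipe.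

3. Step 4.
   - What may go wrong: the electron-rich styrenyl double bond may be cleaved oxidatively back to the aldehyde, or the benzylic position may be over-oxidised in place of the hydride shift.
   - Fallback, from 4 back to 5:
     - The enol ether is hydrolysed with aqueous HCl in THF to arylacetaldehyde F4.
     - F4 is taken by Pinnick oxidation (NaClO2, NaH2PO4, 2-methyl-2-butene, t-BuOH–H2O) to arylacetic acid F5.
     - F5 is esterified with TMSCHN2 in toluene–MeOH to give 5.
     - This costs two more steps, but each is routine and free of chromium.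

**Further compounds**
F1 | step 9 | methyl (2S,3S)-2-(3,4-dihydroxyphenyl)-7-hydroxy-5-[(E)-3-methoxy-3-oxoprop-1-enyl]-2,3-dihydrobenzofuran-3-carboxylate | COC(=O)/C=C/c1cc(O)c2c(c1)[C@H](C(=O)OC)[C@@H](c1ccc(O)c(O)c1)O2
F2 | step 8 | methyl (E)-3-{3,4-bis(tert-butyldimethylsilyloxy)-5-[1-(3,4-bis(tert-butyldimethylsilyloxy)phenyl)-1,3-dimethoxy-3-oxopropan-2-yl]phenyl}acrylate (stereoisomer mixture) | COC(=O)/C=C/c1cc(O[Si](C)(C)C(C)(C)C)c(O[Si](C)(C)C(C)(C)C)c(c1)C(C(=O)OC)C(OC)c1ccc(O[Si](C)(C)C(C)(C)C)c(O[Si](C)(C)C(C)(C)C)c1
F3 | step 8 | methyl (E)-3-{5-[1-(3,4-dihydroxyphenyl)-1,3-dimethoxy-3-oxopropan-2-yl]-3,4-dihydroxyphenyl}acrylate (stereoisomer mixture) | COC(=O)/C=C/c1cc(O)c(O)c(c1)C(C(=O)OC)C(OC)c1ccc(O)c(O)c1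
F4 | step 4 | 2-[5-bromo-2,3-bis(tert-butyldimethylsilyloxy)phenyl]acetaldehyde | O=CCc1cc(Br)cc(O[Si](C)(C)C(C)(C)C)c1O[Si](C)(C)C(C)(C)C
F5 | step 4 | 2-[5-bromo-2,3-bis(tert-butyldimethylsilyloxy)phenyl]acetic acid | OC(=O)Cc1cc(Br)cc(O[Si](C)(C)C(C)(C)C)c1O[Si](C)(C)C(C)(C)C
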